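**Assumptions.** (S)-Terpinen-4-ol is taken as commercially available as a single enantiomer. It is the only stereocenter bought, and it is C-3 of the target (the C(OH)(iPr) carbon). The methyl-bearing CH in the tether (later ring carbon c) is racemic, which is harmless because it epimerizes and is later made sp².

Atom labels used below:
- q = the quaternary C–Me ring-fusion carbon.
- f = the CH ring-fusion carbon.
- a, b, c, d, e = the 7-ring carbons in order from q: a is CH₂ next to q, b is epoxide CH, c is epoxide C–Me, d is CH₂, e is CH–OAr next to f.

## Retrosynthetic overview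
1. The target comes from the epoxide and ester of a cycloheptenol. The epoxide is formed by hydroxyl-directed epoxidation of the trisubstituted b=c alkene, and the ester by acylation of the e–OH.
2. The 7-ring comes from ring expansion of a bicyclo[3.2.0] photoadduct by donor–acceptor cyclobutane fragmentation. The photoadduct comes from an intramolecular enone/enol-ether [2+2] of a 1-acylcyclopentene, which builds the quaternary C–Me (q) and the cyclobutane in one step.
3. The acylcyclopentene comes from (S)-terpinen-4-ol by ozonolysis, then aldol closure of the 5-ring, then addition of a ketal-bearing chain.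
4. Ring order: 5-ring (aldol), then cyclobutane plus the new 5-ring (photocycloaddition), then 7-ring (fragmentation).

## Route

**Step 1**
Reactants: 1 (S)-terpinen-4-ol
Product: 2 TBS ether of 1
Conditions: TBSOTf, 2,6-lutidine, CH₂Cl₂, −78 → 0 °C
Reagents that add atoms: tert-butyldimethylsilyl triflate, CC(C)(C)[Si](C)(C)OS(=O)(=O)C(F)(F)F
Why: Silylation of the tertiary alcohol blocks retro-aldol and dehydration later and later shields one alkene face; the carbinol stereocenter is untouched.

**Step 2**
Reactants: 2
Product: 3 keto-aldehyde, OHC–CH₂–C(OTBS)(iPr)–CH₂CH₂C(O)CH₃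
Conditions: O₃, CH₂Cl₂/MeOH, −78 °C; then PPh₃, −78 °C → rt
Reagents that add atoms: ozone, O=[O+][O-]
Why: Ozonolysis with reductive work-up cleaves the only alkene, converting C3 into the aldehyde (future e) and C4 into the methyl ketone (future q).

**Step 3**
Reactants: 3
Product: 4 enal, 5-(TBSO)-5-isopropyl-2-methylcyclopent-1-ene-1-carbaldehyde
Conditions: pyrrolidine (20 mol %), AcOH (20 mol %), CH₂Cl₂, rt
Reagents that add atoms: none
Why: Amine-catalyzed intramolecular aldol condensation: the aldehyde enamine (f) attacks the methyl ketone (q) in 5-exo fashion, and dehydration gives the conjugated enal, forming the f–q bond and ring A.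

**Step 4**
Reactants: 5 3-methylbut-3-en-2-one
Product: 6 4-bromo-3-methylbutan-2-one
Conditions: HBr (aq. 48 %), 0 °C → rt
Reagents that add atoms: hydrogen bromide, Br
Why: Conjugate (Michael-type) hydrobromination puts Br on the β-CH₂ carbon.

**Step 5**
Reactants: 6
Product: 7 1-bromo-3,3-dimethoxy-2-methylbutane
Conditions: HC(OMe)₃, MeOH, TsOH (cat.), rt
Reagents that add atoms: trimethyl orthoformate, COC(OC)OC; methanol, CO
Why: Ketalization masks the ketone so that a Grignard reagent can be made.

**Step 6**
Reactants: 4 enal; 7 bromoketal
Product: 8 allylic alcohol (e and c epimeric mixture)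
Conditions: Mg, THF (make RMgBr from 7); add 4, −78 → 0 °C; sat. NH₄Cl
Reagents that add atoms: none
Why: Grignard 1,2-addition to the aldehyde attaches the d–c(Me)–b(ketal)–a chain; the new carbinol e is oxidized in the next step and c is later made sp², so the mixture is harmless.

**Step 7**
Reactants: 8
Product: 9 enone (1-acylcyclopentene with the ketal chain)
Conditions: MnO₂ (activated, 20 equiv), CH₂Cl₂, rt
Reagents that add atoms: none
Why: MnO₂ oxidation of the allylic alcohol gives the photoactive enone; the ketal and TBS ether are inert.

**Step 8**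
Reactants: 9
Product: 10 methyl enol ether, CH₂=C(OMe)–CH(Me)–CH₂–C(O)–cyclopentene
Conditions: TMSOTf, i-Pr₂NEt, CH₂Cl₂, −78 → 0 °C; Et₃N-buffered work-up
Reagents that add atoms: none
Why: Gassman-type conversion of the dimethyl ketal to the less-substituted (terminal) methyl enol ether via a TMSOTf-generated oxocarbenium that is deprotonated by the hindered amine; the enone is far less reactive than the ketal.

**Step 9**
Reactants: 10
Product: 11 photoadduct (5-4-5 tricycle: cyclobutyl methyl ether with ring-B cyclopentanone and quaternary q–Me)
Conditions: hν (300 nm, Rayonet), MeCN (5 mM, degassed), 10 °C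
Reagents that add atoms: none
Why: Intramolecular enone/enol-ether [2+2] photocycloaddition closes a five-membered ring by the rule of five, forming f–b and q–a bonds on one face of ring A. The face syn to the isopropyl group is chosen because the bulky OTBS group shields the opposite face and the iPr methine H eclipses the alkene plane (A(1,3) minimization); the cis-fused cyclobutane fixes b relative to f and q.
Proposed new method: a triplet (n,π*) 1-acylcyclopentene reacts with the tethered 2-methoxyalkene to give a 1,4-biradical (first bond f–b), which undergoes spin inversion and closes the cyclobutane. The closest known reaction type is the intramolecular [2+2] of 1,6-heptadien-3-ones and the de Mayo reaction. What is new is using a tetrasubstituted exocyclic-acyl cyclopentene as the acceptor, so that the cyclobutane ends up as a donor–acceptor ring set up for expansion.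

**Step 10**
Reactants: 11
Product: 12 1,4-dione (trans-fused 5-7 bicycle; b and e ketones)
Conditions: BF₃·OEt₂, CH₂Cl₂, −78 → −20 °C; then aq. NaHCO₃; then DBU (0.2 equiv), CH₂Cl₂, 0 °C, 1 h
Reagents that add atoms: water, O
Why: Lewis-acid retro-aldol-type (retro-Mannich-like) fragmentation of the donor–acceptor cyclobutane: the OMe-stabilized oxocarbenium at b and a boron enolate at f form on cleavage of the f–b fusion bond, which expands 5-4 to the 7-ring. Hydrolysis gives the b ketone. DBU equilibrates f to the isomer with e anti to iPr (the target arrangement) and epimerizes c.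

**Step 11**
Reactants: 12
Product: 13 enol triflate b(OTf)=c(Me)
Conditions: Tf₂O, 2,6-di-tert-butyl-4-methylpyridine, CH₂Cl₂, 0 °C
Reagents that add atoms: trifluoromethanesulfonic anhydride, O=S(=O)(C(F)(F)F)OS(=O)(=O)C(F)(F)F
Why: The less hindered b ketone reacts selectively over the neopentyl-type e ketone, and thermodynamic (acid-type) enolization favors the more substituted b=c enol triflate.

**Step 12**
Reactants: 13
Product: 14 cycloheptenone (trisubstituted b=c alkene, e ketone, OTBS)
Conditions: Pd(OAc)₂, PPh₃, Bu₃N, HCO₂H, DMF, 60 °C
Reagents that add atoms: none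
Why: Pd-catalyzed formate reduction of the enol triflate (Cacchi) replaces OTf by H and keeps the alkene position; f equilibrates to the thermodynamic configuration under the amine.

**Step 13**
Reactants: 14
Product: 15 β-hydroxy ketone with free tertiary C–OH
Conditions: TBAF·3H₂O, AcOH (1:1), THF, 45 °C
Reagents that add atoms: none
Why: Acid-buffered fluoride removes the hindered tertiary silyl ether without the basic conditions that would trigger retro-aldol at the f–C3 bond.

**Step 14**
Reactants: 15
Product: 16 cycloheptenediol with the e–OH set
Conditions: Me₄NBH(OAc)₃, AcOH, MeCN, −20 °C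
Reagents that add atoms: none
Why: Evans–Saksena hydroxyl-directed reduction: the C3 alkoxyborohydride delivers hydride intramolecularly to the e ketone through a six-membered transition state. This gives the anti-1,3-diol, which is the relationship in the target, and sets e.

**Step 15**
Reactants: 16
Product: 17 epoxy diol
Conditions: VO(acac)₂ (5 mol %), t-BuOOH, CH₂Cl₂, 0 °C
Reagents that add atoms: tert-butyl hydroperoxide, CC(C)(C)OO
Why: Vanadium-directed (Sharpless-type) epoxidation of the homoallylic e–OH delivers the epoxide oxygen cis to e–O, as in the target, and sets b and c.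

**Step 16**
Reactants: 17; 18 4-acetoxybenzoyl chloride
Product: 19 e-(4-acetoxybenzoate)
Conditions: DMAP, Et₃N, CH₂Cl₂, rt → 40 °C
Reagents that add atoms: none (the acyl donor is 18)
Why: Chemoselective acylation of the secondary e–OH, with the hindered tertiary alcohol left untouched and the epoxide intact.

**Step 17**
Reactants: 19
Product: 20 target
Conditions: K₂CO₃ (cat.), MeOH, 0 °C, 30 min
Reagents that add atoms: none
Why: Aryl acetate methanolysis is much faster than cleavage of the hindered alkyl benzoate, epoxide opening, or transesterification.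

## Compound list
1 | (1S)-1-isopropyl-4-methylcyclohex-3-en-1-ol, (S)-terpinen-4-ol | CC(C)[C@@]1(O)CC=C(C)CC1 | starting material
2 | TBS ether of 1 | CC(C)[C@@]1(O[Si](C)(C)C(C)(C)C)CC=C(C)CC1 | intermediate
3 | 3-(TBSO)-3-isopropyl-6-oxoheptanal (keto-aldehyde) | CC(C)[C@@](CC=O)(CCC(C)=O)O[Si](C)(C)C(C)(C)C | intermediate
4 | (5R)-5-(TBSO)-5-isopropyl-2-methylcyclopent-1-ene-1-carbaldehyde | O=CC1=C(C)CC[C@@]1(O[Si](C)(C)C(C)(C)C)C(C)C | intermediate
5 | 3-methylbut-3-en-2-one | C=C(C)C(C)=O | starting material
6 | 4-bromo-3-methylbutan-2-one | CC(=O)C(C)CBr | intermediate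
7 | 1-bromo-3,3-dimethoxy-2-methylbutane | COC(C)(OC)C(C)CBr | intermediate
8 | allylic alcohol from 4 + 7 (e and c epimeric mixture) | COC(C)(OC)C(C)CC(O)C1=C(C)CC[C@@]1(O[Si](C)(C)C(C)(C)C)C(C)C | intermediate
9 | enone (acyl on the cyclopentene, ketal chain) | COC(C)(OC)C(C)CC(=O)C1=C(C)CC[C@@]1(O[Si](C)(C)C(C)(C)C)C(C)C | intermediate
10 | methyl enol ether | C=C(OC)C(C)CC(=O)C1=C(C)CC[C@@]1(O[Si](C)(C)C(C)(C)C)C(C)C | intermediate
11 | [2+2] photoadduct (c epimeric mixture) | CC(C)[C@]1(O[Si](C)(C)C(C)(C)C)CC[C@]2(C)C[C@@]3(OC)C(C)CC(=O)[C@@]123 | intermediate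
12 | trans-fused 5-7 1,4-dione (c epimeric) | CC(C)[C@]1(O[Si](C)(C)C(C)(C)C)CC[C@]2(C)CC(=O)C(C)CC(=O)[C@H]21 | intermediate
13 | enol triflate | CC(C)[C@]1(O[Si](C)(C)C(C)(C)C)CC[C@]2(C)CC(OS(=O)(=O)C(F)(F)F)=C(C)CC(=O)[C@H]21 | intermediate
14 | cycloheptenone (OTBS) | CC(C)[C@]1(O[Si](C)(C)C(C)(C)C)CC[C@]2(C)CC=C(C)CC(=O)[C@H]21 | intermediate
15 | hydroxy-cycloheptenone | CC(C)[C@]1(O)CC[C@]2(C)CC=C(C)CC(=O)[C@H]21 | intermediate
16 | cycloheptenediol | CC(C)[C@]1(O)CC[C@]2(C)CC=C(C)C[C@H](O)[C@H]21 | intermediate
17 | epoxy diol | CC(C)[C@]1(O)CC[C@]2(C)C[C@@H]3O[C@]3(C)C[C@H](O)[C@H]21 | intermediate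
18 | 4-acetoxybenzoyl chloride | CC(=O)Oc1ccc(C(=O)Cl)cc1 | starting material
19 | 4-acetoxybenzoate of 17 | CC(C)[C@]1(O)CC[C@]2(C)C[C@@H]3O[C@]3(C)C[C@H](OC(=O)c3ccc(OC(C)=O)cc3)[C@H]21 | intermediate
20 | target | CC(C)[C@]1(O)CC[C@]2(C)C[C@@H]3O[C@]3(C)C[C@H](OC(=O)c3ccc(O)cc3)[C@H]21 | target

## Totals
- Total steps: 17.
- Longest linear sequence: 15 steps (1 → 2 → 3 → 8 → 9 → 10 → 11 → 12 → 13 → 14 → 15 → 16 → 17 → 19 → 20, through Steps 1–3 and 6–17).

## Three steps most likely to fail
1. **Step 9, the proposed new [2+2].** The risks are low quantum efficiency with the tetrasubstituted enone, competing Paternò–Büchi reaction, and the wrong face relative to iPr.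
   - Fallback (known chemistry, different approach): Cu-mediated 1,4-allylation of enal 4 to form q, then methallylmagnesium chloride addition to the aldehyde, then Grubbs-II ring-closing metathesis to the cycloheptene, which leads to 16 after TBS removal.
2. **Step 11, regio- and chemoselective enol triflation.** The b ketone must react over e, and toward c rather than toward the neopentyl a carbon.
   - Fallback: form the thermodynamic TMS enol ether of b, do a Rubottom oxidation to the c-hydroxy-b-ketone, reduce b, then selectively activate b–OH and close the epoxide with base. This avoids the alkene altogether.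
3. **Step 14, configuration at e.** Hydroxyl-directed hydride delivery may give the e epimer, since undirected attack would be from the face opposite C3.
   - Fallback: reduce with NaBH₄/CeCl₃ and install the ester with inversion by Mitsunobu reaction with 4-acetoxybenzoic acid (PPh₃, DIAD) on the epimeric alcohol.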